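A flat curve tempts one to call a flask finished.

| flask | left-handed substrate | right-handed substrate | reagent | free catalyst | temperature | remark | time |
|---|---|---|---|---|---|---|---|
| eta | 0.051 M | 0.051 M | 1.1 equiv | 0.2 mol% | 0 °C | run made earlier |  |
| beta | 0.051 M | 0.051 M | 1.1 equiv | 0.13 mol% | 11 °C | run made earlier |  |
| epsilon | 0.051 M | 0.051 M | 1.1 equiv | 0.3 mol% | 0 °C | run made earlier |  |
| zeta | 0.10 M | 0.10 M | 1.1 equiv | 0.2 mol% | 11 °C | run made earlier |  |
| north-east | 0.051 M | 0.051 M | 1.10 equiv | 0.2 mol% | 5 °C | everything together at the start | 2.5 d |
| south-east | 0.051 M | 0.051 M | 1.10 equiv (fed, over 50 h) | 0.2 mol% |  | the addition at −35 °C, then warmed to 5 °C; the feed brings no volume worth counting | 2.5 d |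
| east | 0.051 M | 0.051 M | 1.10 equiv (in portions, 2, over 50 h) | 0.2 mol% | 5 °C | first portion at the start, last at 50 h | 2.5 d |
| south | 0.051 M | 0.051 M | 1.10 equiv (fed, over 50 h) | 0.2 mol% | 5 °C | all else is in the flask from the start; the feed brings no volume worth counting | 2.5 d |

| run | time / d | left-handed product / % |
|---|---|---|
| eta | 0.167 | 11.3 |
| eta | 0.500 | 19.0 |
| eta | 0.833 | 21.6 |
| eta | 1.25 | 23.6 |
| eta | 2.08 | 29.0 |
| eta | 2.50 | 30.2 |
| beta | 0.167 | 10.1 |
| beta | 0.500 | 19.6 |
| beta | 0.833 | 23.0 |
| beta | 1.25 | 27.3 |
| beta | 2.08 | 29.0 |
| beta | 2.50 | 29.6 |
| epsilon | 0.167 | 14.4 |
| epsilon | 0.500 | 20.3 |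
| epsilon | 0.833 | 25.1 |
| epsilon | 1.25 | 28.1 |
| epsilon | 2.08 | 29.4 |
| epsilon | 2.50 | 31.6 |
| zeta | 0.500 | 34.5 |
| zeta | 1.04 | 38.4 |
| zeta | 1.67 | 40.1 |
| zeta | 2.08 | 40.9 |
| zeta | 2.50 | 42.2 |

(readings scatter by 1 percentage point)

- the flask with the highest amount of left-handed product, in percent of the left-handed substrate and right-handed substrate together charged ("all alike" if they lie within 1.5 percentage points) (north-east / south-east / east / south / all alike)
- final left-handed product, as a percentage of the left-handed substrate and right-handed substrate together charged, in north-east
- final left-handed product, as a percentage of the left-handed substrate and right-handed substrate together charged, in south-east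
- final left-handed product, as a percentage of the left-handed substrate and right-handed substrate together charged, in east
- final left-handed product, as a percentage of the left-handed substrate and right-handed substrate together charged, in south

- free catalyst is single-handed; left-handed substrate and right-handed substrate are mirror images of each other, charged as a racemate, each of them at the stated concentration

Q: What does the last eta reading say?

A: Left-handed product stands at 30.2 % of both substrates charged. Left-handed substrate is half of that charge, so a fraction 0.396 of it remains. Reagent was charged at 1.1 equiv, so it remains too. Yet between the last two readings the product gains 1.2 percentage points.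

Q: What do you carry from run to run?

A: The budget: the natural log of one over the fraction of left-handed substrate left at the end. It counts the time constants the flask has lived through, in a pseudo-first-order picture. Eta gives 0.926, and beta gives 0.896. I take their mean for 5 °C, 0.911.

Q: Does more catalyst buy more budget?

A: Going from 0.2 mol% in eta to 0.3 mol% in epsilon moves it to 1.00.

Q: What does move it?

A: Zeta gives 1.86, a factor 2.08 over beta, with concentrations up by 1.96. Zeta also differs from beta in loading, 0.2 mol% against 0.13 mol%, but from eta to epsilon a factor 1.50 in loading moved the budget by a factor 1.08. At a fixed rate constant a first-order log drop does not depend on the substrate's own concentration, so I read the budget as following reagent concentration.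

Q: Then hold reagent back. What happens?

A: By 0.500 d, beta has spent 55.5 % of its budget. So the early part of the beta run counts. My reckoning for north-east is 29.9 %. East starts with half the reagent, so I give it half the budget and count nothing for the last portion, and that reckoning gives 18.3 %. I put no figure on south or on south-east.

The forecast names north-east, with 30.5 % there, 16 % in south-east, 19 % in east and 13.5 % in south. Its ground for east and south: “Holding reagent back wastes the catalyst's early life”.

The flasks give 30.3 % in north-east, 19.1 % in south-east, 19.1 % in east and 16.5 % in south, so north-east leads and the forecast stands.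

    2 free catalyst → spent catalyst (k = 920 M⁻¹ h⁻¹, Ea = 38.0 kJ mol⁻¹)
    reagent + free catalyst + right-handed substrate → free catalyst + right-handed product (k = 260 M⁻² h⁻¹, Ea = 42.0 kJ mol⁻¹)
    reagent + free catalyst + left-handed substrate → free catalyst + left-handed product (k = 19000 M⁻² h⁻¹, Ea = 35.0 kJ mol⁻¹)
    (constants at 5 °C)

North-east keeps a fraction 39 % of its left-handed substrate, a budget of 0.929 against the 0.911 carried. The gap between north-east and south is 14 points, and it falls to 5.8 points with the passing of two free catalyst into spent catalyst taken away, so 7.9 points of the gap goes with that step. For the neighbour of north-east charged with 4.40 equiv of reagent, I scale the budget with the reagent to 3.65, and that reckoning gives a fraction 0.0260 of left-handed substrate left and 48.7 % left-handed product. That flask computes to 49.5 %, with 0.91 % of its left-handed substrate left.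

(The numbers in the tables come from a simulation on assumed constants, and the scatter is random.)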